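I decide to follow one ratio through these flasks, not a full set of curves.

| flask | substrate | reagent | remark | time |
|---|---|---|---|---|
| Wednesday's | 0.32 M | 0.304 M | run made earlier |  |
| Saturday's | 0.45 M | 0.304 M | run made earlier |  |
| Tuesday's | 0.70 M | 0.304 M | run made earlier |  |
| Thursday's | 0.32 M | 0.15 M | run made earlier |  |
| grey | 0.32 M (fed, over 8.0 min) | 0.304 M | all else is in the flask from the start; the feed brings no volume worth counting | 12 min |
| violet | 0.32 M | 0.304 M | everything together at the start | 12 min |
| green | 0.32 M | 0.304 M (fed, over 8.0 min) | all else is in the flask from the start; the feed brings no volume worth counting | 12 min |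
| red | 0.32 M | 0.304 M (in portions, 4, over 8.0 min) | first portion at the start, last at 8.0 min | 12 min |

| run | time / min | over-reaction product / % | target / % |
|---|---|---|---|
| Wednesday's | 1.50 | 0 | 2.3 |
| Wednesday's | 4.00 | 0.8 | 7.6 |
| Wednesday's | 8.00 | 8.6 | 15.3 |
| Wednesday's | 12.0 | 14.8 | 18.3 |
| Saturday's | 0.500 | 0 | 0 |
| Saturday's | 1.33 | 0.2 | 1.2 |
| Saturday's | 3.00 | 1.1 | 4.0 |
| Saturday's | 8.00 | 8.2 | 15.5 |
| Tuesday's | 2.00 | 0.8 | 3.4 |
| Tuesday's | 4.00 | 0.9 | 8.4 |
| Tuesday's | 5.00 | 1.6 | 9.8 |
| Tuesday's | 8.00 | 5.4 | 14.3 |
| Thursday's | 2.00 | 0 | 1.3 |
| Thursday's | 4.00 | 1.8 | 6.3 |
| Thursday's | 5.00 | 2.6 | 6.8 |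
| Thursday's | 8.00 | 3.0 | 13.9 |

(each reading ± 1 percentage point)

- the analysis behind the earlier runs scatters by 1 percentage point, standard deviation
- candidate steps: substrate -> intermediate; reagent + intermediate -> target; reagent + target -> over-reaction product

- the flask that comes out highest in amount of over-reaction product, in percent of the substrate charged; "all alike" if 1.5 percentage points covers them all (grey / violet / green / red / all alike)
- amount of over-reaction product at the end, in percent of the substrate charged, grey
- amount of over-reaction product at the end, in percent of the substrate charged, violet
- amount of over-reaction product at the end, in percent of the substrate charged, green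
- amount of over-reaction product at the end, in percent of the substrate charged, red

In the candidate steps, over-reaction product comes from target. So over any stretch, the gain in target plus the gain in over-reaction product is target made, and the gain in over-reaction product is target used. From the start to 8.00 min, Wednesday's run gives a quotient of 2.78. Over the same stretch, Thursday's run gives 5.63, twice as much, with target close at 15.3% and 13.9%; both quotients are readings and carry the scatter. Over Wednesday's last stretch, from 8.00 min to 12.0 min, the quotient falls to 1.48, a reading with the scatter of its four numbers. This quotient of two rates is my made-to-used ratio.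

Both steps take reagent, so at any moment reagent cancels in the quotient of their rates, and time with it. What remains goes as intermediate over target. Thursday's run has 0.15 M of reagent against 0.304 M, so I read its intermediate as standing higher against target. At 8.00 min, Thursday's run holds 3.0% of over-reaction product against Wednesday's 8.6%.

My own reckoning follows. Violet is Wednesday's recipe, so I expect near 14.8%. Red starts with a quarter of its reagent, 0.0760 M, less than Thursday's 0.15 M, and green's reagent comes in by feed, so I expect both to end below violet. Grey receives its substrate over 8.0 min, so it lags too.

The forecast also names violet, with 14.5%, and gives grey 7%, green 10%, red 11%. Its ground for green is “Feeding reagent keeps reagent low early and lets intermediate build up”.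

The simulation gives violet 14.8%, green 12.7%, red 12.2%, grey 8.60%. Violet is highest, ahead of green by 2.1 percentage points. Green sits 2.7 points above the forecast's number, its widest gap.

    substrate → intermediate (k = 7.10 × 10⁻⁴ s⁻¹)
    reagent + intermediate → target (k = 0.0360 M⁻¹ s⁻¹)
    reagent + target → over-reaction product (k = 0.00950 M⁻¹ s⁻¹)

Violet ends with intermediate at 7.17% and target at 18.1%. I take Wednesday's 1.48 for violet's end. Dividing it by intermediate over target gives a reading of 3.75 for the selectivity factor: target step over over-reaction step. The neighbour is violet charged with 0.80 M of substrate. It ends with intermediate at 14.3% and target at 17.8%. The same factor gives it a made-to-used ratio of 2.99, twice violet's. That neighbour ends with 7.93% of over-reaction product, in percent of its own larger substrate charge, against violet's 14.8%.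

The readings were computed on assumed constants; the scatter is artificial.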